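The product levels off early. In the alder run it reads 24.7% at 5.00 d and 24.8% at 6.00 d, while the electrophile keeps falling, so in that run most of the electrophile goes elsewhere.

| setting | alder | oak | larch | flask |
|---|---|---|---|---|
| electrophile | 0.020 M | 0.020 M | 0.020 M | 0.020 M |
| nucleophile | 0.016 M | 0.016 M | 0.0080 M | 0.0160 M |
| free base | 5 mM | 20 mM | 10 mM | 10.0 mM |
| protic impurity | 0.020 M | 0.020 M | 0.020 M | 0.0200 M |
| remark | run made earlier | run made earlier | run made earlier |  |
| time |  |  |  | 10 d |

| run | time / d | electrophile / % | product / % |
|---|---|---|---|
| alder | 0.417 | 68.5 | 11.0 |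
| alder | 1.25 | 43.9 | 18.8 |
| alder | 2.00 | 28.9 | 21.6 |
| alder | 3.00 | 20.1 | 24.1 |
| alder | 5.00 | 11.3 | 24.7 |
| alder | 6.00 | 9.4 | 24.8 |
| oak | 0.417 | 69.2 | 12.5 |
| oak | 1.25 | 41.7 | 20.2 |
| oak | 2.00 | 28.6 | 22.7 |
| oak | 3.00 | 20.2 | 22.2 |
| oak | 5.00 | 10.7 | 25.4 |
| oak | 6.00 | 6.4 | 24.5 |
| larch | 1.25 | 48.0 | 8.4 |
| larch | 2.50 | 28.6 | 13.1 |
| larch | 4.00 | 18.3 | 12.6 |
| larch | 5.00 | 14.4 | 13.9 |
| larch | 6.00 | 13.5 | 14.4 |

(readings scatter by 1 percentage point)

- the earlier runs do not show how much of nucleophile is bound; that part of a forecast is a guess

- part of the electrophile that has reacted at 10 d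
- share of free nucleophile in free nucleophile and protonated nucleophile together, at 10 d

How much electrophile remains? At 5.00 d the alder and oak runs read 11.3% and 10.7%, although their base differs by a factor of 4.00, so I read the flask from them. Alder's tail, as read, falls at 0.253 /d, and carried on from its last reading that leaves 3.41%, so I reckon on 96.6% reacted in this flask.

How much acid reaches the base? I assume one acid set free per product and take alder's last product reading for this flask, which gives an estimated 4.96 mM. The acid load, meaning equivalents of acid per equivalent of base charged, is 0.496, about half in this flask.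

Does acid reach the nucleophile? From their own last readings alder reckons to a load of 0.992 and oak to 0.245, yet those product readings are 24.8% and 24.5%. So I guess that the base takes the acid first and that the nucleophile in this flask stays free, with a reckoned 5.04 mM of base in reserve.

The forecast gives 96% of the electrophile reacted and 40% of the nucleophile free. For the binding it weighs “acid released is at most about 19 mM against 10 mM base” and calls its share a guess, whereas I commit to the product's acid.

The flask gives 96.3% of the electrophile reacted and 99.7% of the nucleophile free.

    acid set free + free base ⇌ salt of the base, settled at all times (K = 5.48 × 10⁶ /M)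
    electrophile + protic impurity → quenched substrate (k = 0.0222 /M/min)
    nucleophile + acid set free ⇌ protonated nucleophile, settled at all times (K = 17000 /M)
    nucleophile ⇌ dormant form (K = 20.2, k = 3.08 × 10⁻⁴ /min)
    electrophile + nucleophile → acid set free + product (k = 0.0151 /M/min)

In the flask at 10.0 d the product stands at 25.6%, a load of 0.511, with 48.9% of the free base left. For the neighbouring flask with 0.050 M of electrophile and the same base I reckon, from alder's product reading, a load of 1.24, above one. Its product comes out at 20.7%, a load of 1.03. Its free base falls to 0.142% of its charge, and the free share of its nucleophile is 31.4%.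

Readings and results were computed on assumed constants; scatter was added.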